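All runs are calculated with made-up constants; the scatter is artificial.

Two questions stood on this flask, and I reckoned them from Sunday's run, down a ladder of time scales.

- Sunday's: substrate 0.083 M; acid 2.49 mM; scavenger 1 equiv; run made earlier
- flask: substrate 0.083 M; acid 2.49 mM; scavenger 0.500 equiv; time 1.0 h

- Sunday's (time / min: substrate / %, target / %): 2.00: 95.0, 2.1; 4.00: 88.3, 5.7; 6.00: 85.6, 7.5; 8.00: 80.6, 10.0; 10.0: 79.6, 9.6; 12.0: 74.2, 12.5

(each reading ± 1 percentage point)

- part of the substrate that has reacted at 1.0 h
- pH of the solution at 1.0 h

- acid is the free proton; pH is minus the decimal logarithm of its molar concentration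
- what has gone from substrate into another species counts as reacted, even if it can come back
- no earlier run changes the charge of scavenger; that part of a forecast is a guess

The acid came first: by 12.0 min Sunday's flask had lost 21.4 mM of substrate, more than the 2.49 mM of acid charged, and the loss was still running. So I took the acid as an unconsumed catalyst and the pH as that of its charge. The total loss came next, read off Sunday's last reading as a constant k_L of 0.0249 min⁻¹ with a half-life of 27.8 min. Target came last, holding half of that loss in the last reading. Target gained per substrate present per minute gave a reading of the pseudo-first-order constant k_T, 0.0120 min⁻¹, smaller than k_L, and hence 58.0 min for t_T, the target half-life, the time in which the target route by itself halves the substrate.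

Counting the target route by itself, t_T gave an estimate of 51.2% reacted at 1.0 h; counting the total loss as running on unchanged, k_L gave 77.5%. I committed to the middle, 64.3%, and the charge of 0.500 equiv of scavenger stayed a guess.

The forecast gave 68% (range 45% to 85%) and pH 2.6 (range 2.55 to 3), noting that "Halving the scavenger is untested".

The flask gave 65.7% reacted and pH 2.60.

    substrate ⇌ dormant form (K = 0.520, k = 1.50 × 10⁻⁴ s⁻¹)
    weak acid ⇌ conjugate base + acid, settled at all times (K = 3.20 × 10⁻⁶ M)
    substrate → weak acid + target (k = 6.00 × 10⁻⁵ s⁻¹)
    substrate + acid → weak acid + acid + target (k = 0.0620 L mol⁻¹ s⁻¹)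
    weak acid + scavenger → scavenged by-product (k = 0.0500 L mol⁻¹ s⁻¹)
    substrate + weak acid ⇌ idle adduct, settled at all times (K = 17.0 L mol⁻¹)

In this flask substrate and dormant form relax, by that step by itself, with a half-life of 0.439 h, shorter than t_T, and the step to dormant form had 84% of its turnover up to 1.0 h behind it by 0.500 h. For the neighbour charged with 0.010 M of acid, t_T scaled in proportion to acid, as a rough estimate of mine, comes to 0.241 h, below that relaxation half-life, and at 1.00 h that neighbour held 78.2% target and 8.81% dormant form, against 17.4% dormant form in this flask.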